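## Structural features

The target is a 3,4-disubstituted γ-butyrolactone (O1, C2 carbonyl, C3, C4, C5). C3 carries an exocyclic, E-configured trisubstituted double bond to C6, which bears ring B (3-hydroxy-4,5-dimethoxyphenyl). C4 carries the methylene C7 that leads to ring A (4-hydroxy-3-methoxyphenyl). C4 (R) is the only stereocentre and lies between the sp2 carbon C3 and the oxymethylene C5, so no neighbouring centre can relay to it and the task is one of absolute configuration alone. The arylidene lactone is the fragile part: it is a Michael acceptor, it can lose its geometry, it would be reduced under hydrogenolysis, and migration of the double bond into the ring would erase C4. The two free phenols are acidic and oxidisable, and the lactone opens in aqueous base but closes again on acidification. The real difficulty is to install C4 cheaply in high enantiomeric purity and then to build the E-alkene at C3 without making C4 planar. The key step exploits the fact that C7, C4 and C5 (with O1) are the three carbons of an epichlorohydrin unit and C3 is a malonate carbon. In the bicyclic lactone made from the two, C7 is the cyclopropane methylene, and opening the C7–C3 bond with the ring A nucleophile gives the C4-benzyl lactone with a carboxyl left on C3 for the olefination.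

## Logic of the disconnections

15 ⇒ 12 + 13. The C3=C6 double bond is cut. It is the only carbon–carbon link between ring B and the lactone, and an alkene conjugated to a carbonyl is the retron of a carbonyl condensation. With a carboxyl on C3 the condensation is decarboxylative, so neither a strong base nor a separate dehydration is needed. The target falls into 13, used as bought, and 12, which holds the stereocentre. The forward step must form the C3–C6 bond at a carbon that becomes quaternary in 14 faster than 12 simply loses CO2, must favour the E isomer, must leave C4 untouched and must tolerate free phenols.

12 ⇒ 10. No skeletal bond is cut: the C3 carboxyl is traced back to its methyl ester and the ring A phenol to its silyl ether. The ester is the second activating group that the cyclopropane opening needs, and the silyl ether is the mask that the organomagnesium step needs. Both are removed by hydroxide in one operation, so no separate deprotection step follows. The forward step passes through the ring-opened 11, which must re-close on acidification, and the free malonic acid must not be heated.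

10 ⇒ 7 + 8. The C7–aryl bond is cut, with reconnection of C7 to C3 as a cyclopropane. This places the polar bond formation at an unhindered CH2 that is doubly activated through the ring, and removes ring A and one ring-carbon substituent in one stroke. The stereocentre is a spectator of this bond. The forward step demands attack at the cyclopropane methylene and not at either carbonyl group or at the ring-fusion CH.

8 ⇒ 2 ⇒ 1. The carbon–magnesium bond goes back to the carbon–bromine bond of 2, and the O–Si bond of 2 to the phenol of 1. The bromine of 1 already sits para to the hydroxyl, which is the ring A pattern, so no regiochemical question arises. The demand is only that the phenol mask survives magnesium and copper and leaves under the hydroxide of the later hydrolysis.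

7 ⇒ 3 + 4. Three bonds are cut: C3–C7, C3–C4 and the acyl–oxygen bond O1–C2. All three form in one flask from 3 acting as a double nucleophile and 4 acting as a double electrophile, with lactonisation of the released alkoxide onto the cis ester. The gain is maximal: a bicyclic, enantioenriched precursor from two bulk chemicals in one step. The demand is mechanistic fidelity: the anion of 3 must open the epoxide of 4 first (via 5 and 6), because direct displacement of chloride would lead to the mirror-image bicycle.

## Other disconnections considered

Alternative 1: The cut is the O1–C5 bond, which takes the lactone back to the prochiral cyclobutanone A1. In the forward direction a Baeyer–Villiger monooxygenase of the cyclohexanone monooxygenase family (NADPH recycling, O2, buffer) would insert oxygen into one of the two enantiotopic C(O)–CH2 bonds and give the (R)-lactone A2.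
- In its favour: the stereocentre would be created catalytically from an achiral substrate, the oxidant is air, and no low-temperature organometallic step is needed. Strained 3-substituted cyclobutanones are generally well accepted by this enzyme class.
- Against it here: A1 must be made first (ketene [2+2] cycloaddition to an allylarene, then dechlorination; about three steps). The sense and level of enantioselection for a bulky, electron-rich benzyl group would have to be found by enzyme screening. A2 has no activating group on C3, so the arylidene would need a strong-base aldol reaction on protected partners, a separate dehydration and a deprotection.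
- Comparison: both plans arrive at a C4-benzyl lactone, but the chosen plan delivers it with a C3 carboxyl that is used twice (to activate the cyclopropane, then to drive the olefination). Mechanistically the alternative is a protein-controlled desymmetrisation, whereas the chosen plan transfers the chirality of a bulk building block through SN2 events. The alternative is the better in catalytic asymmetric character, mildness and freedom from stoichiometric metal reagents, and it is not exposed to loss of enantiopurity through a second mechanistic channel as step 2 is. In step economy it is worse (about eight steps against five).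

Alternative 2: The cut is the C4–C5 bond with transposition of the double bond: the C5 carbon is moved from C4 onto the oxygen of a C6 carbinol, giving the stannylmethyl ether A4 of the (R,E)-allylic alcohol A3. In the forward direction, tin–lithium exchange on A4 with n-BuLi at −78 °C would give an α-alkoxymethyl carbanion. This would undergo a [2,3] shift through a five-membered envelope transition state, forming C4–C5 on the alkene face from which the C6–O bond departs and moving the double bond to C3=C6, to give A5.
- In its favour: the stereocentre and the alkene geometry would arise in one concerted, suprafacial event. With a substituent on the central alkene carbon (here CH2OTBS), the C6 aryl group is expected to turn away from it in the transition state, and this is the arrangement that places ring B cis to C4 as the target requires. The geometry would thus be set kinetically at low temperature.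
- Against it here: A3 must be both enantioenriched at C6 and geometrically pure at its trisubstituted alkene, since each element is translated directly into C4. The wrong alkene isomer, or the other transition-state conformer, would deliver the enantiomeric centre. Stoichiometric organotin and n-BuLi are needed, and a [1,2] shift can compete at the benzylic C6–O bond. A5 is at the diol oxidation level, so desilylation, chemoselective allylic oxidation with lactonisation and removal of two acetal protecting groups would follow.
- Comparison: the alternative builds the acyclic skeleton first and closes the lactone last, whereas the chosen plan holds the lactone from step 2 onwards. It relays chirality from C6 to C4 by a pericyclic process instead of drawing it from the chiral pool. In kinetic control of the double-bond geometry it is the better, and in independence from amine-mediated equilibration it is at least the equal. In step economy (more than ten steps, three protecting groups, two redox adjustments) and reagent burden it is clearly worse.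

Alternative 3: The cut is the C6–aryl bond, giving the (R)-α-methylene lactone A6 and the ring B aryl iodide A7. In the forward direction Pd(OAc)2 with Bu4NCl and NaHCO3 in DMF (ligand-free phase-transfer Heck conditions) would bring about oxidative addition of A7 to zerovalent palladium, syn carbopalladation of the exocyclic alkene with the aryl group going to C6, and syn β-hydride elimination to the bis(methoxymethyl) ether A8. Acid would then free the phenols.
- In its favour: it is convergent and introduces ring B last, so analogues would need only another aryl halide. The E geometry follows from the syn-addition and syn-elimination sequence. The conditions avoid hot amine. A6 could be drawn from the same cyclopropane opening (a C3 carboxylic acid with formaldehyde and a secondary amine), so both plans can share their source of chirality.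
- Against it here: the tertiary alkylpalladium at C3 has the C4 hydrogen available as well as the two C6 hydrogens, and that hydrogen lies syn to palladium when the metal adds anti to the benzyl group. Elimination in that direction, or re-addition of the palladium hydride, would give the endocyclic butenolide and destroy the only stereocentre. The 1,1-disubstituted acceptor alkene of A6 is prone to polymerise, and A7 (iodine meta to the oxygen substituents) is not a simple commercial compound.
- Comparison: the carbon skeleton and the origin of C4 can be identical up to the coupling, and there the alternative is the equal. It is the better in convergence and late-stage variation of ring B. It is the worse mechanistically, because the stereocentre stands next to the reacting organometallic centre, whereas in the chosen plan C4 is never adjacent to a metal-bearing carbon. It is also the worse in step count (about nine with the preparation of A7).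

Key step: step 3

Remarks before the steps:
- Locants: lactone O1, C2 (C=O), C3, C4, C5; C6 is the arylidene carbon on C3; C7 is the benzylic CH2 on C4.
- Ring A is carried as its tert-butyldimethylsilyl ether and not as an acetal ether. It survives magnesium and copper, falls off under the hydroxide of step 4, and allows strongly acidic re-lactonisation there. The ring B hydroxyl of 13 is left free because it is meta to the formyl group and does not deactivate it.
- The ring opening in step 3 does create a centre at C3. It is a malonate-type C–H, is labile, and is drawn in the expected trans form (3S,4R) in 10 and 12; its ratio has no bearing on the route.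
- The configurational path was checked by the SN2 bookkeeping: (R)-4 gives (1S,5R)-7 (one inversion at the epoxide carbon), and this gives (4R) in 10, 12 and 15.

## Route

Step 1
Reactants: 1 4-bromo-2-methoxyphenol
Product: 2 tert-butyl(4-bromo-2-methoxyphenoxy)dimethylsilane
Conditions: TBSCl, imidazole, DMF, rt
Reagents that add atoms: tert-butyldimethylsilyl chloride, CC(C)(C)[Si](C)(C)Cl
Why: Standard O-silylation of a phenol with imidazole as base and nucleophilic catalyst; the aryl bromide and methyl ether are inert, and the silyl ether masks the acidic O–H that would otherwise quench the organomagnesium reagent.

Step 2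
Reactants: 3 dimethyl malonate; 4 (R)-epichlorohydrin
Product: 7 methyl (1S,5R)-2-oxo-3-oxabicyclo[3.1.0]hexane-1-carboxylate, via epoxy malonate 5 (not isolated), via cyclopropylcarbinol diester 6 (not isolated)
Conditions: NaOMe, MeOH, rt, then reflux
Reagents that add atoms: none
Why: Tandem alkylation, cyclopropanation and lactonisation: the malonate anion opens the epoxide of 4 at its CH2 terminus, the alkoxide displaces chloride to give 5, and the re-formed malonate anion closes the three-membered ring by 3-exo-tet attack on the epoxide CH carbon of 5 with inversion, which fixes the future C4. The alkoxide of 6 lactonises onto the cis ester, releasing methoxide that carries the base cycle, and the cis ring fusion is the only one possible, so C1 follows from C5.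

Step 3
Reactants: 2 tert-butyl(4-bromo-2-methoxyphenoxy)dimethylsilane; 7 methyl (1S,5R)-2-oxo-3-oxabicyclo[3.1.0]hexane-1-carboxylate
Product: 10 methyl (3S,4R)-4-{4-[(tert-butyldimethylsilyl)oxy]-3-methoxybenzyl}-2-oxotetrahydrofuran-3-carboxylate, via aryl Grignard reagent 8 (not isolated), via bromomagnesium enolate 9 (not isolated)
Conditions: Mg, THF, 45 °C; then 7, CuI (10 mol%), THF, −30 to 0 °C; aq NH4Cl
Reagents that add atoms: none
Why: Magnesium insertion into 2 gives 8, which transmetallates to CuI to form an arylcuprate; this attacks the unsubstituted cyclopropane carbon C7 of 7 from the side opposite the C7–C3 bond in an SN2-like homoconjugate addition (formally oxidative addition to a trivalent copper alkyl and reductive elimination), the closest known reaction type being the copper-catalysed opening of cyclopropane-1,1-dicarbonyl compounds by Grignard reagents. Ring strain and the two carbonyl groups on C3 make the malonate-type enolate 9 the leaving group, so the C7–aryl bond forms as the C7–C3 bond breaks. No ring is closed: the three-membered ring is opened and the lactone is kept. C4 is not a reacting centre, so the configuration fixed in step 2 passes unchanged into 10 as 4R. The only new stereocentre, C3, arises when 9 is protonated in the NH4Cl quench and should settle trans to the C4 benzyl group (3S) under thermodynamic control because it stays acidic; it is erased in step 5. The step needs chemoselectivity for the cyclopropane over the ester and lactone carbonyls and regioselectivity for CH2 over the ring-fusion CH: copper catalysis at low temperature makes the nucleophile soft, the methylene is the unhindered and doubly activated site, 7 has no acidic hydrogen to quench the reagent, and once opened the substrate is masked as enolate 9 against further addition. The aryl silyl ether and the methyl ethers are inert under these conditions.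

Step 4
Reactants: 10 methyl (3S,4R)-4-{4-[(tert-butyldimethylsilyl)oxy]-3-methoxybenzyl}-2-oxotetrahydrofuran-3-carboxylate
Product: 12 (3S,4R)-4-(4-hydroxy-3-methoxybenzyl)-2-oxotetrahydrofuran-3-carboxylic acid, via hydroxy malonate trisodium salt 11 (not isolated)
Conditions: NaOH, MeOH/H2O, 0 °C to rt; then 2 M HCl to pH 1, rt
Reagents that add atoms: sodium hydroxide, [Na+].[OH-]
Why: Saponification: excess hydroxide hydrolyses the methyl ester, opens the lactone and cleaves the base-labile aryl silyl ether to give 11, and acidification re-closes the five-membered lactone onto either carboxyl of the malonic acid. C4 bears no acidic hydrogen and is unaffected; the mixture is kept at or below room temperature so that the malonic acid does not lose CO2.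

Step 5
Reactants: 12 (3S,4R)-4-(4-hydroxy-3-methoxybenzyl)-2-oxotetrahydrofuran-3-carboxylic acid; 13 3-hydroxy-4,5-dimethoxybenzaldehyde
Product: 15 (3E,4R)-3-(3-hydroxy-4,5-dimethoxybenzylidene)-4-(4-hydroxy-3-methoxybenzyl)dihydrofuran-2(3H)-one, via carbinol adduct 14 (not isolated)
Conditions: piperidine, pyridine, 90 °C, N2
Reagents that add atoms: none
Why: Knoevenagel condensation in the Doebner modification, applied to a monosubstituted malonic half ester: piperidine activates 13 as its iminium ion, the enol of 12 adds through C3 to give 14 (or its piperidino analogue), and anti decarboxylative elimination forms the C3=C6 bond. The E isomer (aryl anti to the lactone carbonyl) is the thermodynamic one and should be reached because the addition and amine conjugate addition are reversible. The C4 hydrogen is not activated by the carbonyl, so the stereocentre should not be touched, and the meta hydroxyl of 13 and the phenol of 12 are tolerated as in condensations of hydroxybenzaldehydes.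

## Compound list

1 | 4-bromo-2-methoxyphenol | COc1cc(Br)ccc1O | starting material
2 | tert-butyl(4-bromo-2-methoxyphenoxy)dimethylsilane | COc1cc(Br)ccc1O[Si](C)(C)C(C)(C)C | intermediate
3 | dimethyl malonate | COC(=O)CC(=O)OC | starting material
4 | (R)-epichlorohydrin | ClC[C@H]1CO1 | starting material
5 | dimethyl 2-{[(2R)-oxiran-2-yl]methyl}malonate (in the flask partly as its sodium enolate) | COC(=O)C(C(=O)OC)C[C@@H]1CO1 | intermediate (not isolated)
6 | dimethyl (2R)-2-(hydroxymethyl)cyclopropane-1,1-dicarboxylate (in the flask as its sodium alkoxide) | OC[C@@H]1CC1(C(=O)OC)C(=O)OC | intermediate (not isolated)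
7 | methyl (1S,5R)-2-oxo-3-oxabicyclo[3.1.0]hexane-1-carboxylate | C1[C@H]2COC(=O)[C@@]12C(=O)OC | intermediate
8 | {4-[(tert-butyldimethylsilyl)oxy]-3-methoxyphenyl}magnesium bromide | COc1cc([Mg]Br)ccc1O[Si](C)(C)C(C)(C)C | intermediate (not isolated)
9 | bromomagnesium enolate of 10 (4R) | COC(=O)C1=C(O[Mg]Br)OC[C@@H]1Cc2ccc(O[Si](C)(C)C(C)(C)C)c(OC)c2 | intermediate (not isolated)
10 | methyl (3S,4R)-4-{4-[(tert-butyldimethylsilyl)oxy]-3-methoxybenzyl}-2-oxotetrahydrofuran-3-carboxylate (trans; C3 labile) | COc1cc(C[C@H]2COC(=O)[C@@H]2C(=O)OC)ccc1O[Si](C)(C)C(C)(C)C | intermediate
11 | 2-[(2R)-1-hydroxy-3-(4-hydroxy-3-methoxyphenyl)propan-2-yl]propanedioic acid (in the flask as its trisodium salt) | OC[C@H](Cc1ccc(O)c(OC)c1)C(C(=O)O)C(=O)O | intermediate (not isolated)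
12 | (3S,4R)-4-(4-hydroxy-3-methoxybenzyl)-2-oxotetrahydrofuran-3-carboxylic acid (trans; C3 labile) | COc1cc(C[C@H]2COC(=O)[C@@H]2C(=O)O)ccc1O | intermediate
13 | 3-hydroxy-4,5-dimethoxybenzaldehyde | COc1cc(C=O)cc(O)c1OC | starting material
14 | (4R)-3-[hydroxy(3-hydroxy-4,5-dimethoxyphenyl)methyl]-4-(4-hydroxy-3-methoxybenzyl)-2-oxotetrahydrofuran-3-carboxylic acid (mixture at C3 and the carbinol carbon) | COc1cc(C[C@H]2COC(=O)C2(C(=O)O)C(O)c3cc(O)c(OC)c(OC)c3)ccc1O | intermediate (not isolated)
15 | (3E,4R)-3-(3-hydroxy-4,5-dimethoxybenzylidene)-4-(4-hydroxy-3-methoxybenzyl)dihydrofuran-2(3H)-one | COc1cc(C[C@H]2COC(=O)/C2=C/c2cc(O)c(OC)c(OC)c2)ccc1O | target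

## Step count and least certain steps

Total step count: 5. Longest linear sequence: 4 steps (3 and 4 to 7, then 10, 12, 15; equally 1 to 2, then 10, 12, 15).

Step 3 (key step). The most likely failure is direct addition of the aryl Grignard reagent to the ester or lactone carbonyl, together with copper-mediated homocoupling of the aryl reagent. The electron-rich bromide inserts magnesium slowly, and uncatalysed 1,2-addition competes whenever the cuprate is formed or consumed too slowly. Fallback, setting out from 7 and 2 and returning at 10:
- 7 would be opened with HBr in acetic acid at room temperature to methyl (3S,4R)-4-(bromomethyl)-2-oxotetrahydrofuran-3-carboxylate F1. Bromide attacks the same methylene and C4 is untouched.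
- The C7–aryl bond would then be made by nickel-catalysed reductive cross-electrophile coupling of F1 with 2 (NiBr2·glyme, 4,4'-di-tert-butyl-2,2'-bipyridine, Zn, NaI, DMA, 60 °C). This needs no preformed organometallic nucleophile and so cannot add to the carbonyl groups.

Step 5. The most likely failure is protodecarboxylation of the malonic half acid outrunning carbon–carbon bond formation, because C3 must become quaternary next to the substituted C4. A secondary concern is incomplete equilibration to the E isomer. Fallback, setting out from 12 and returning at 15 by the classical aldol and dehydration sequence:
- 12 would be decarboxylated deliberately (toluene, 110 °C) to (R)-4-(4-hydroxy-3-methoxybenzyl)dihydrofuran-2(3H)-one F2.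
- F2 would be silylated (TBSCl, imidazole) to (R)-4-{4-[(tert-butyldimethylsilyl)oxy]-3-methoxybenzyl}dihydrofuran-2(3H)-one F3, and 13 likewise to 3-[(tert-butyldimethylsilyl)oxy]-4,5-dimethoxybenzaldehyde F4.
- The lithium enolate of F3 (LDA, THF, −78 °C) would add to F4 to give the aldol adduct (4R)-3-{hydroxy[3-(tert-butyldimethylsilyloxy)-4,5-dimethoxyphenyl]methyl}-4-{4-[(tert-butyldimethylsilyl)oxy]-3-methoxybenzyl}dihydrofuran-2(3H)-one F5.
- Mesylation and elimination (MsCl, Et3N, then DBU) would give the bis-silyl ether of the target, (3E,4R)-3-{3-[(tert-butyldimethylsilyl)oxy]-4,5-dimethoxybenzylidene}-4-{4-[(tert-butyldimethylsilyl)oxy]-3-methoxybenzyl}dihydrofuran-2(3H)-one F6.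
- Bu4NF buffered with AcOH in THF would release 15.

Step 2. The most likely failure is leakage of enantiomeric purity, because direct displacement of chloride by the malonate anion competes with epoxide opening and leads to the mirror-image bicycle. Oligomerisation of the epoxide would also cost yield. The enantiomeric purity would be checked at 10, and a crystalline later intermediate could be used for upgrading. Fallback, setting out from 3 and returning at 7: the sodium salt of 3 (NaH, THF/DMF, 0 °C to rt, then warming) would be alkylated with commercial (S)-oxiran-2-ylmethyl 3-nitrobenzenesulfonate F7. With a sulfonate leaving group, direct displacement is expected to precede epoxide opening; this reversed order, starting from the opposite glycidyl configuration, passes through the same epoxide 5 and on through 6 to 7.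

Step 4. The most likely failure is loss of CO2 from the free malonic acid during acidification and concentration, or incomplete re-lactonisation of the ring-opened acid. Fallback, setting out from 10 and returning at 12, avoiding strong base and strong acid: the silyl ether would be removed with Bu4NF and AcOH in THF to give methyl (3S,4R)-4-(4-hydroxy-3-methoxybenzyl)-2-oxotetrahydrofuran-3-carboxylate F8, and its methyl ester would be hydrolysed enzymatically (pig liver esterase, phosphate buffer pH 7.5, acetone cosolvent, rt) and acidified gently to 12.

## Further compounds

F1 | step 3 | methyl (3S,4R)-4-(bromomethyl)-2-oxotetrahydrofuran-3-carboxylate | BrC[C@H]1COC(=O)[C@@H]1C(=O)OC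
F2 | step 5 | (R)-4-(4-hydroxy-3-methoxybenzyl)dihydrofuran-2(3H)-one | COc1cc(C[C@H]2COC(=O)C2)ccc1O
F3 | step 5 | (R)-4-{4-[(tert-butyldimethylsilyl)oxy]-3-methoxybenzyl}dihydrofuran-2(3H)-one | COc1cc(C[C@H]2COC(=O)C2)ccc1O[Si](C)(C)C(C)(C)C
F4 | step 5 | 3-[(tert-butyldimethylsilyl)oxy]-4,5-dimethoxybenzaldehyde | COc1cc(C=O)cc(O[Si](C)(C)C(C)(C)C)c1OC
F5 | step 5 | (4R)-3-{hydroxy[3-(tert-butyldimethylsilyloxy)-4,5-dimethoxyphenyl]methyl}-4-{4-[(tert-butyldimethylsilyl)oxy]-3-methoxybenzyl}dihydrofuran-2(3H)-one | COc1cc(C[C@H]2COC(=O)C2C(O)c3cc(O[Si](C)(C)C(C)(C)C)c(OC)c(OC)c3)ccc1O[Si](C)(C)C(C)(C)C
F6 | step 5 | (3E,4R)-3-{3-[(tert-butyldimethylsilyl)oxy]-4,5-dimethoxybenzylidene}-4-{4-[(tert-butyldimethylsilyl)oxy]-3-methoxybenzyl}dihydrofuran-2(3H)-one | COc1cc(C[C@H]2COC(=O)/C2=C/c3cc(O[Si](C)(C)C(C)(C)C)c(OC)c(OC)c3)ccc1O[Si](C)(C)C(C)(C)C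
F7 | step 2 | (S)-oxiran-2-ylmethyl 3-nitrobenzenesulfonate | O=[N+]([O-])c1cccc(c1)S(=O)(=O)OC[C@@H]1CO1
F8 | step 4 | methyl (3S,4R)-4-(4-hydroxy-3-methoxybenzyl)-2-oxotetrahydrofuran-3-carboxylate | COc1cc(C[C@H]2COC(=O)[C@@H]2C(=O)OC)ccc1O
A1 | alternative 1 | 3-[4-(methoxymethoxy)-3-methoxybenzyl]cyclobutan-1-one | COCOc1ccc(CC2CC(=O)C2)cc1OC
A2 | alternative 1 | (R)-4-[4-(methoxymethoxy)-3-methoxybenzyl]dihydrofuran-2(3H)-one | COCOc1ccc(C[C@H]2COC(=O)C2)cc1OC
A3 | alternative 2 | (1R,2E)-2-{[(tert-butyldimethylsilyl)oxy]methyl}-1-[3,4-dimethoxy-5-(methoxymethoxy)phenyl]-4-[3-methoxy-4-(methoxymethoxy)phenyl]but-2-en-1-ol | O[C@H](c1cc(OCOC)c(OC)c(OC)c1)/C(CO[Si](C)(C)C(C)(C)C)=C/Cc1ccc(OCOC)c(OC)c1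
A4 | alternative 2 | tributylstannylmethyl ether of A3 (R,E) | CCCC[Sn](CCCC)(CCCC)CO[C@H](c1cc(OCOC)c(OC)c(OC)c1)/C(CO[Si](C)(C)C(C)(C)C)=C/Cc1ccc(OCOC)c(OC)c1
A5 | alternative 2 | (2R,3E)-3-{[(tert-butyldimethylsilyl)oxy]methyl}-4-[3,4-dimethoxy-5-(methoxymethoxy)phenyl]-2-[3-methoxy-4-(methoxymethoxy)benzyl]but-3-en-1-ol | OC[C@H](Cc1ccc(OCOC)c(OC)c1)/C(CO[Si](C)(C)C(C)(C)C)=C\c1cc(OCOC)c(OC)c(OC)c1
A6 | alternative 3 | (R)-4-[4-(methoxymethoxy)-3-methoxybenzyl]-3-methylenedihydrofuran-2(3H)-one | COCOc1ccc(C[C@H]2COC(=O)C2=C)cc1OC
A7 | alternative 3 | 5-iodo-1,2-dimethoxy-3-(methoxymethoxy)benzene | COCOc1cc(I)cc(OC)c1OC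
A8 | alternative 3 | (3E,4R)-3-[3,4-dimethoxy-5-(methoxymethoxy)benzylidene]-4-[3-methoxy-4-(methoxymethoxy)benzyl]dihydrofuran-2(3H)-one | COCOc1ccc(C[C@H]2COC(=O)/C2=C/c2cc(OCOC)c(OC)c(OC)c2)cc1OC
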